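Locants (pyrano[3,4-b]pyran): O1, C2 (heptyl), C3, C4 (ketone), C4a, C5, C6 (decyl), O7, C8 (lactone C=O), C8a. Ring A is the lactone ring (O7) and ring B the dihydropyranone ring (O1).
Retrosynthesis: the C5 and C6 hydrogens are removed first (2-pyranone 18, C6 flat). C4a=C8a and O7–C6 are then cut together, which unzips both rings to the acyclic ene-dione tert-butyl oxalate 13. Compound 13 is the opened form of the 2,5-dialkylfuran 12, which is cut at the oxalate ester, the furan–CH2 bond (epoxide opening) and the furan–decyl bond.
Enabling feature: C6–C5–C4a–C4 is a four-carbon unit oxygenated at both ends, a latent but-2-ene-1,4-dione and hence a furan. In the ene-dione, C4a is β to the C6 ketone and α to the C4 ketone, so a phosphine adding there turns this acceptor carbon into an acyl ylide, and the oxalyl carbonyl C8a hangs from O1 at six-ring distance.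
Forward order: the chain is joined on the furan (steps 1 and 3), the oxalate is placed on O1 (step 5) and the furan is opened (step 6). Ring B (Wittig, C4a=C8a) and then ring A (O7 onto C6, loss of water) close in one flask (step 7), and the helper C5=C6 unsaturation is removed in step 8.
Stereochemistry: C2 (S) comes from (S)-1,2-epoxynonane (hydrolytic kinetic resolution) and is never touched again. C6 (R) is set last by catalyst-controlled hydrogenation of the 2-pyranone.

Key step: step 7

Assumption: the (S)-configured diphosphine is taken to deliver hydrogen to the face that gives (6R). If a test run shows the opposite sense, the (R)-ligand is used and nothing else changes.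

Step 1
Reactants: 1 furan; 2 1-bromodecane
Product: 4 2-decylfuran, via 2-furyllithium 3 (not isolated)
Conditions: furan (1.5 equiv), n-BuLi (1.0 equiv), THF, −78 → 0 °C; then 2, 0 °C → rt
Reagents that add atoms: none
Why: α-Lithiation of furan followed by SN2 alkylation of the 2-furyllithium with a primary bromide is the standard entry to 2-alkylfurans.

Step 2
Reactants: 5 (±)-1,2-epoxynonane
Product: 6 (S)-1,2-epoxynonane
Conditions: (S,S)-(salen)Co(OAc) [salen = N,N'-bis(3,5-di-tert-butylsalicylidene)cyclohexane-1,2-diamine dianion] (0.5 mol %), H2O (0.55 equiv), neat, 0 °C → rt; distillation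
Reagents that add atoms: none
Why: In the hydrolytic kinetic resolution of a terminal epoxide the (S,S)-catalyst should hydrolyse the (R)-epoxide selectively, so the (S)-epoxide that becomes C2 is left behind.

Step 3
Reactants: 4 2-decylfuran; 6 (S)-1,2-epoxynonane
Product: 8 (S)-1-(5-decylfuran-2-yl)nonan-2-ol, via (5-decylfuran-2-yl)lithium 7 (not isolated)
Conditions: n-BuLi (1.05 equiv), THF, 0 °C → rt; then 6, 0 °C → rt; H2O quench
Reagents that add atoms: none
Why: Lithiation at the free α-position and SN2 opening of the epoxide at its unsubstituted carbon is a known furan homologation, and the carbinol stereocentre is not involved, so (S) is retained.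

Step 4
Reactants: 9 oxalyl chloride; 10 tert-butanol
Product: 11 tert-butyl chlorooxoacetate
Conditions: 9 (1.2 equiv), Et2O, 0 °C → rt; concentrate, use crude
Reagents that add atoms: none
Why: Mono-alcoholysis of a diacid chloride stops at the half ester chloride because the second acyl chloride is less reactive towards the hindered alcohol.

Step 5
Reactants: 8 (S)-1-(5-decylfuran-2-yl)nonan-2-ol; 11 tert-butyl chlorooxoacetate
Product: 12 tert-butyl (S)-1-(5-decylfuran-2-yl)nonan-2-yl oxalate
Conditions: pyridine (1.5 equiv), DMAP (5 mol %), CH2Cl2, 0 °C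
Reagents that add atoms: none
Why: O-Acylation of a secondary alcohol with an alkyl oxalyl chloride is routine, occurs at oxygen only and leaves the stereocentre unchanged.

Step 6
Reactants: 12 tert-butyl (S)-1-(5-decylfuran-2-yl)nonan-2-yl oxalate
Product: 13 tert-butyl (8S,11Z)-10,13-dioxotricos-11-en-8-yl oxalate
Conditions: dimethyldioxirane (1.1 equiv, solution in acetone), CH2Cl2, −20 → 0 °C; evaporate cold, use at once
Reagents that add atoms: dimethyldioxirane, CC1(C)OO1
Why: Oxidative ring opening of a 2,5-dialkylfuran to the cis-but-2-ene-1,4-dione by a dioxirane is a known neutral reaction whose only by-product is acetone, so the elimination-prone β-oxalyloxy ketone meets neither acid nor base.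

Step 7
Reactants: 13 tert-butyl (8S,11Z)-10,13-dioxotricos-11-en-8-yl oxalate
Product: 18 (S)-6-decyl-2-heptyl-2,3-dihydropyrano[3,4-b]pyran-4,8-dione, via acyl ylide 14 (not isolated), via keto ester 15 (not isolated), via keto acid 16 (not isolated), via lactol 17 (not isolated)
Conditions: PBu3 (1.1 equiv), PhCO2H (0.1 equiv), dry toluene, 0 → 50 °C; then CF3CO2H (20 equiv), rt → 45 °C, same flask
Reagents that add atoms: none
Why: Proposed new method: tributylphosphine adds reversibly to the ene-dione (phospha-Michael addition) and a proton shift relayed by benzoic acid gives the acyl-stabilised ylide 14, in which C4a has changed from acceptor carbon to nucleophile; 14 attacks the nearer oxalyl carbonyl C8a and the oxaphosphetane collapses to Bu3P=O and the enol ether bond C4a=C8a (ring B, 6-exo-trig), the closest known reaction types being ylide formation from 1,2-diacylethenes and phosphines and the intramolecular Wittig olefination of ester carbonyls that gives chromones and furans. Because both groups sit on a ring double bond, the C8 ester and the 2-oxododecyl arm of 15 are held cis, so after acidolysis of the tert-butyl ester the carboxyl oxygen O7 adds to the C6 ketone (pseudo-acid lactol 17, ring A, 6-exo-trig) and the former ketone oxygen leaves as water to give the 2-pyranone, as in the cyclodehydration of 5-oxo-2-enoic acids and of levulinic acid. No stereocentre is created (the lactol carbon C6 becomes sp2) and C2 is a spectator. The step needs three selectivities: (a) C4a rather than C5 as ylide site, secured by the reversibility of the addition together with ring size, since only the C4a ylide can close a six-membered ring while the C5 ylide would need a seven-membered one; (b) C8a rather than C8 as the carbonyl attacked, secured by ring size and by the bulk of the tert-butyl ester; (c) Wittig closure rather than β-elimination of the oxalate, helped because ylide conjugation removes the ketone character of C4.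

Step 8
Reactants: 18 (S)-6-decyl-2-heptyl-2,3-dihydropyrano[3,4-b]pyran-4,8-dione
Product: 19 (2S,6R)-6-decyl-2-heptyl-2,3,5,6-tetrahydropyrano[3,4-b]pyran-4,8-dione (CNP0087259.1)
Conditions: Ru(OAc)2[(S)-3,5-tBu-MeOBIPHEP] (1 mol %), HBF4·OEt2 (2 mol %), H2 (60 bar), i-PrOH/CH2Cl2, 60 °C
Reagents that add atoms: none
Why: Asymmetric hydrogenation of 6-alkyl-2-pyranones with cationic ruthenium biaryl-diphosphine catalysts is known to reduce the C5=C6 bond and stop at the 5,6-dihydro stage, so the catalyst face sets C6 (R) while the tetrasubstituted push-pull C4a=C8a bond should stay.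

Compound list
1 | furan | c1ccoc1 | starting material
2 | 1-bromodecane | CCCCCCCCCCBr | starting material
3 | 2-furyllithium | [Li]c1ccco1 | intermediate
4 | 2-decylfuran | CCCCCCCCCCc1ccco1 | intermediate
5 | (±)-1,2-epoxynonane | CCCCCCCC1CO1 | starting material
6 | (S)-1,2-epoxynonane | CCCCCCC[C@H]1CO1 | intermediate
7 | (5-decylfuran-2-yl)lithium | [Li]c1ccc(CCCCCCCCCC)o1 | intermediate
8 | (S)-1-(5-decylfuran-2-yl)nonan-2-ol | CCCCCCC[C@H](O)Cc1ccc(CCCCCCCCCC)o1 | intermediate
9 | oxalyl chloride | ClC(=O)C(=O)Cl | starting material
10 | tert-butanol | CC(C)(C)O | starting material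
11 | tert-butyl chlorooxoacetate | CC(C)(C)OC(=O)C(=O)Cl | intermediate
12 | tert-butyl (S)-1-(5-decylfuran-2-yl)nonan-2-yl oxalate | CCCCCCC[C@H](OC(=O)C(=O)OC(C)(C)C)Cc1ccc(CCCCCCCCCC)o1 | intermediate
13 | tert-butyl (8S,11Z)-10,13-dioxotricos-11-en-8-yl oxalate | CCCCCCC[C@H](OC(=O)C(=O)OC(C)(C)C)CC(=O)/C=C\C(=O)CCCCCCCCCC | intermediate
14 | tert-butyl (8S)-10,13-dioxo-11-(tributyl-λ5-phosphanylidene)tricosan-8-yl oxalate (acyl ylide) | CCCCCCC[C@H](OC(=O)C(=O)OC(C)(C)C)CC(=O)C(CC(=O)CCCCCCCCCC)=P(CCCC)(CCCC)CCCC | intermediate
15 | tert-butyl (S)-2-heptyl-4-oxo-5-(2-oxododecyl)-3,4-dihydro-2H-pyran-6-carboxylate (keto ester) | CCCCCCC[C@H]1CC(=O)C(CC(=O)CCCCCCCCCC)=C(O1)C(=O)OC(C)(C)C | intermediate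
16 | (S)-2-heptyl-4-oxo-5-(2-oxododecyl)-3,4-dihydro-2H-pyran-6-carboxylic acid (keto acid) | CCCCCCC[C@H]1CC(=O)C(CC(=O)CCCCCCCCCC)=C(O1)C(=O)O | intermediate
17 | (2S)-6-decyl-2-heptyl-6-hydroxy-2,3,5,6-tetrahydropyrano[3,4-b]pyran-4,8-dione (lactol, both C6 epimers) | CCCCCCC[C@H]1CC(=O)C2=C(O1)C(=O)OC(O)(CCCCCCCCCC)C2 | intermediate
18 | (S)-6-decyl-2-heptyl-2,3-dihydropyrano[3,4-b]pyran-4,8-dione | CCCCCCC[C@H]1CC(=O)C2=C(O1)C(=O)OC(CCCCCCCCCC)=C2 | intermediate
19 | (2S,6R)-6-decyl-2-heptyl-2,3,5,6-tetrahydropyrano[3,4-b]pyran-4,8-dione | CCCCCCCCCC[C@@H]1CC2=C(O[C@@H](CCCCCCC)CC2=O)C(=O)O1 | target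

Total steps: 8. Longest linear sequence: 6 (steps 1, 3, 5, 6, 7, 8).

Steps most likely to fail

Step 7. Four processes could spoil it.
- The phosphine may add at C5 and the two ylides may not equilibrate.
- The oxalate may be lost by β-elimination before the ylide forms.
- The ester-carbonyl olefination may be too slow for a fully substituted ylide carbon.
- The acid stage may drift towards a Paal–Knorr-type furan closure.

The fallback uses known reactions only and sets out from alcohol 8. An oxa-Pictet–Spengler reaction with glyoxylic acid monohydrate (TsOH·H2O cat., MeCN, 4 Å molecular sieves) closes ring B regiospecifically on the furan β-carbon. It gives (6S)-2-decyl-6-heptyl-6,7-dihydro-4H-furo[3,2-c]pyran-4-carboxylic acid F1 as a mixture at C4 that does not matter. Dimethyldioxirane then opens the furan to (6S)-6-heptyl-4-oxo-3-[(Z)-2-oxododecylidene]tetrahydropyran-2-carboxylic acid F2. A catalytic amount of Et3N moves the hydrogen next to the carboxyl group onto the exocyclic carbon (vinylogous enolisation towards the push-pull alkene). This comes back to the route at keto acid 16, which is closed to 18 with CF3CO2H as in the second half of step 7.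

Step 8. Facial selectivity on this more heavily substituted 2-pyranone may be poor, or reduction may run on past the dihydro stage. The fallback sets the centre by ketone reduction instead of alkene hydrogenation and sets out from keto ester 15, isolated by leaving out the acid stage of step 7. A ketoreductase selected from a panel for (R)-delivery (NADP+, i-PrOH recycling, buffer/DMSO) should give tert-butyl (S)-2-heptyl-5-[(R)-2-hydroxydodecyl]-4-oxo-3,4-dihydro-2H-pyran-6-carboxylate F3. CF3CO2H then removes the tert-butyl group and lactonises it with retention, coming back at target 19.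

Step 6. The oxalate may be lost by β-elimination, or the ene-dione may oligomerise while it is concentrated and handled. The fallback never isolates the ene-dione and sets out from furan 12. Sensitised photooxygenation (O2, tetraphenylporphyrin, visible light, CH2Cl2, −78 °C) gives the furan endoperoxide tert-butyl (2S)-1-(4-decyl-2,3,7-trioxabicyclo[2.2.1]hept-5-en-1-yl)nonan-2-yl oxalate F4 (both facial isomers). A first equivalent of PBu3 reduces it in the cold to 13, and a second equivalent carries straight on, so the route is rejoined at ylide 14.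

Further compounds
F1 | step 7 | (6S)-2-decyl-6-heptyl-6,7-dihydro-4H-furo[3,2-c]pyran-4-carboxylic acid | CCCCCCC[C@H]1Cc2oc(CCCCCCCCCC)cc2C(O1)C(=O)O
F2 | step 7 | (6S)-6-heptyl-4-oxo-3-[(Z)-2-oxododecylidene]tetrahydropyran-2-carboxylic acid | CCCCCCC[C@H]1CC(=O)/C(=C\C(=O)CCCCCCCCCC)C(O1)C(=O)O
F3 | step 8 | tert-butyl (S)-2-heptyl-5-[(R)-2-hydroxydodecyl]-4-oxo-3,4-dihydro-2H-pyran-6-carboxylate | CCCCCCC[C@H]1CC(=O)C(C[C@H](O)CCCCCCCCCC)=C(O1)C(=O)OC(C)(C)C
F4 | step 6 | tert-butyl (2S)-1-(4-decyl-2,3,7-trioxabicyclo[2.2.1]hept-5-en-1-yl)nonan-2-yl oxalate | CCCCCCCCCCC12C=CC(C[C@H](CCCCCCC)OC(=O)C(=O)OC(C)(C)C)(OO1)O2
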